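**Plan**
1. Retrosynthesis: the C3 hydroxyl is traced back to a C3–B bond (retention), C2 to a carbon that carried a removable carboxyl group, and then C1–C2 and C3–C4 are cut together.
2. Enabling feature: the carbonyl carbon C1 and the benzylic methylene C4 sit on neighbouring carbons (C8a, C4a) of the benzene ring, so a 2-methylbenzaldehyde is a latent o-quinodimethane (C1=C8a–C4a=C4) that takes up C2=C3, offered as an (E)-3-borylacryloyl dienophile, in one [4+2] event.
3. Further cuts: aryl C5–pyranone C6' (Stille) and aryl C6–phenyl (Suzuki–Miyaura on a triflate of 2,4-dihydroxy-6-methylbenzaldehyde).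
4. Forward order: the benzene ring is bought and decorated (phenyl, bromine, benzyl ether); ring B is closed by photoenolization/Diels–Alder; then auxiliary off, pyranone on, C1 carbinol to ketone, decarboxylation at C2, and C–B to C–OH last.
5. Stereochemistry: the only stereocentre of the target, C3 (S), is set in the cycloaddition by the (S)-4-benzyloxazolidinone on the dienophile and passed from boron to oxygen with retention; C1 and C2 are transient.

Key step: step 7

Remark: 6-chloro-4-hydroxy-2H-pyran-2-one, a known compound of malonyl dichloride chemistry, is taken to be purchasable.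

**Step 1**
Reactants: 1 2,4-dihydroxy-6-methylbenzaldehyde
Product: 2 4-formyl-3-hydroxy-5-methylphenyl trifluoromethanesulfonate
Conditions: PhNTf2, Et3N, CH2Cl2, 0 °C to rt
Reagents that add atoms: N-phenylbis(trifluoromethanesulfonimide), O=S(=O)(N(c1ccccc1)S(=O)(=O)C(F)(F)F)C(F)(F)F
Why: The 2-hydroxyl is held in a hydrogen bond to the formyl group, so the more acidic, unchelated 4-hydroxyl should be sulfonylated selectively (chemoselective O-triflation of a phenol).

**Step 2**
Reactants: 2 4-formyl-3-hydroxy-5-methylphenyl trifluoromethanesulfonate; 3 phenylboronic acid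
Product: 4 2-hydroxy-6-methyl-4-phenylbenzaldehyde
Conditions: Pd(PPh3)4 (cat.), K3PO4, 1,4-dioxane, 90 °C
Reagents that add atoms: none
Why: Suzuki–Miyaura coupling of the electron-poor aryl triflate (para to the formyl group) should install the phenyl ring, the free salicylaldehyde hydroxyl being tolerated as its phenoxide.

**Step 3**
Reactants: 4 2-hydroxy-6-methyl-4-phenylbenzaldehyde
Product: 5 3-bromo-6-hydroxy-2-methyl-4-phenylbenzaldehyde
Conditions: NBS, MeCN, 0 °C to rt
Reagents that add atoms: N-bromosuccinimide, O=C1CCC(=O)N1Br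
Why: Electrophilic aromatic bromination should go para to the phenol oxygen (also ortho to methyl and meta to the formyl group), which is the electronically preferred site of this phenol.

**Step 4**
Reactants: 5 3-bromo-6-hydroxy-2-methyl-4-phenylbenzaldehyde
Product: 6 6-(benzyloxy)-3-bromo-2-methyl-4-phenylbenzaldehyde
Conditions: BnBr, K2CO3, DMF, 50 °C
Reagents that add atoms: benzyl bromide, BrCc1ccccc1
Why: Williamson etherification; the benzyl ether prevents excited-state proton transfer from the ortho hydroxyl, which would quench photoenolization, and is removable later by hydrogenolysis.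

**Step 5**
Reactants: 7 (S)-4-benzyloxazolidin-2-one; 8 propiolic acid
Product: 9 (S)-4-benzyl-3-propioloyloxazolidin-2-one
Conditions: DCC, DMAP (cat.), CH2Cl2, −20 to 0 °C
Reagents that add atoms: none
Why: Carbodiimide-mediated N-acylation of the oxazolidinone should give the alkynoyl imide, the low temperature limiting amine addition to the ynoate.

**Step 6**
Reactants: 9 (S)-4-benzyl-3-propioloyloxazolidin-2-one
Product: 10 (S)-4-benzyl-3-[(E)-3-(4,4,5,5-tetramethyl-1,3,2-dioxaborolan-2-yl)acryloyl]oxazolidin-2-one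
Conditions: B2pin2, CuCl (cat.), Xantphos (cat.), KOt-Bu (cat.), t-BuOH, THF, 0 °C to rt
Reagents that add atoms: bis(pinacolato)diboron, CC1(C)OB(OC1(C)C)B1OC(C)(C)C(C)(C)O1
Why: Copper-catalysed conjugate borylation of the ynoyl imide: syn addition of the copper–boryl species puts boron on the terminal carbon and protonation of the vinylcopper with retention gives the E-alkene (boron trans to the carbonyl), with bulky tert-butoxide used so that the imide is not cleaved.

**Step 7**
Reactants: 6 6-(benzyloxy)-3-bromo-2-methyl-4-phenylbenzaldehyde; 10 (S)-4-benzyl-3-[(E)-3-(4,4,5,5-tetramethyl-1,3,2-dioxaborolan-2-yl)acryloyl]oxazolidin-2-one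
Product: 12 (S)-4-benzyl-3-[(1R,2R,3S)-8-(benzyloxy)-5-bromo-1-hydroxy-6-phenyl-3-(4,4,5,5-tetramethyl-1,3,2-dioxaborolan-2-yl)-1,2,3,4-tetrahydronaphthalene-2-carbonyl]oxazolidin-2-one, via photoenol 11 (not isolated)
Conditions: hν (365 nm LED), Ti(Oi-Pr)4 (2 equiv), 10 (1.5 equiv), degassed toluene, rt
Reagents that add atoms: none
Why: Excitation (n,π*) of aldehyde 6 is followed by 1,5-hydrogen transfer from the ortho methyl group to give hydroxy-o-quinodimethane 11 (hydroxyl turned outward), which titanium holds as its dienolate while binding both imide carbonyls of 10, and a concerted suprafacial [4+2] cycloaddition then restores the benzene ring. The closest known reaction type is the photoenolization/Diels–Alder reaction of 2-methylbenzaldehydes with enones and acrylic acid derivatives promoted by Ti(Oi-Pr)4, combined with the use of 3-borylacryloyl oxazolidinones as dienophiles in which boron stands for a hydroxyl group. Ring B (C1–C2–C3–C4–C4a–C8a) is closed by an intermolecular [4+2] cycloaddition, endo with respect to the imide carbonyl. C3 is fixed by the dienophile face, since in the chelated s-cis imide the 4-benzyl group of the (S)-auxiliary shields one face and the diene adds to the other, which gives 3S; C2 follows from C3 through the E geometry of the alkene (boron and acyl trans) and C1 from the endo, titanium-bridged arrangement (hydroxyl cis to the acyl group), both being erased later. The step needs regioselectivity (acyl-bearing carbon to the carbinol terminus, boron-bearing carbon to the methylene terminus), secured by the polarisation of both partners and by the titanium bridge between dienol oxygen and imide, and chemoselectivity, secured because only the aldehyde absorbs at 365 nm while the aryl bromide and benzyl ether are photostable there. The two cis adducts from the two dienophile faces are diastereomers, so the wanted one can be purified by chromatography.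

**Step 8**
Reactants: 12 (S)-4-benzyl-3-[(1R,2R,3S)-8-(benzyloxy)-5-bromo-1-hydroxy-6-phenyl-3-(4,4,5,5-tetramethyl-1,3,2-dioxaborolan-2-yl)-1,2,3,4-tetrahydronaphthalene-2-carbonyl]oxazolidin-2-one
Product: 13 benzyl (1R,2R,3S)-8-(benzyloxy)-5-bromo-1-hydroxy-6-phenyl-3-(4,4,5,5-tetramethyl-1,3,2-dioxaborolan-2-yl)-1,2,3,4-tetrahydronaphthalene-2-carboxylate
Conditions: BnOH, n-BuLi, THF, −78 to 0 °C; aq. NH4Cl
Reagents that add atoms: benzyl alcohol (as lithium benzyloxide), OCc1ccccc1
Why: Transesterification of the N-acyloxazolidinone with lithium benzyloxide (attack at the exocyclic carbonyl, as for cycloadducts of this auxiliary) releases the auxiliary for recovery and gives an ester that can later be removed without base, leaving the C–B bond and the stereocentres untouched.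

**Step 9**
Reactants: 14 6-chloro-4-hydroxy-2H-pyran-2-one
Product: 15 4-(benzyloxy)-6-chloro-2H-pyran-2-one
Conditions: BnOH, PPh3, DIAD, THF, 0 °C to rt
Reagents that add atoms: benzyl alcohol, OCc1ccccc1
Why: Mitsunobu reaction: the acidic 4-hydroxyl (a vinylogous acid) is alkylated on oxygen under neutral conditions, which avoids C3-benzylation and displacement of the 6-chloride.

**Step 10**
Reactants: 15 4-(benzyloxy)-6-chloro-2H-pyran-2-one
Product: 16 4-(benzyloxy)-6-(tributylstannyl)-2H-pyran-2-one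
Conditions: (Bu3Sn)2, Pd(PPh3)4 (cat.), toluene, 100 °C
Reagents that add atoms: hexabutylditin, CCCC[Sn](CCCC)(CCCC)[Sn](CCCC)(CCCC)CCCC
Why: Palladium-catalysed stannylation of the activated vinylogous acyl chloride with the ditin (oxidative addition, tin–tin transmetalation, reductive elimination) should give the stannyl pyranone.

**Step 11**
Reactants: 13 benzyl (1R,2R,3S)-8-(benzyloxy)-5-bromo-1-hydroxy-6-phenyl-3-(4,4,5,5-tetramethyl-1,3,2-dioxaborolan-2-yl)-1,2,3,4-tetrahydronaphthalene-2-carboxylate; 16 4-(benzyloxy)-6-(tributylstannyl)-2H-pyran-2-one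
Product: 17 benzyl (1R,2R,3S)-8-(benzyloxy)-5-[4-(benzyloxy)-2-oxo-2H-pyran-6-yl]-1-hydroxy-6-phenyl-3-(4,4,5,5-tetramethyl-1,3,2-dioxaborolan-2-yl)-1,2,3,4-tetrahydronaphthalene-2-carboxylate
Conditions: Pd2(dba)3 (cat.), P(2-furyl)3, CuI (cat.), NMP, 60 °C
Reagents that add atoms: none
Why: Stille coupling (oxidative addition of zerovalent palladium to the aryl bromide, copper-assisted transmetalation from the stannyl pyranone, reductive elimination) under neutral, fluoride-free conditions, so that the secondary alkyl boronate, the free carbinol and the benzyl ester are not engaged.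

**Step 12**
Reactants: 17 benzyl (1R,2R,3S)-8-(benzyloxy)-5-[4-(benzyloxy)-2-oxo-2H-pyran-6-yl]-1-hydroxy-6-phenyl-3-(4,4,5,5-tetramethyl-1,3,2-dioxaborolan-2-yl)-1,2,3,4-tetrahydronaphthalene-2-carboxylate
Product: 18 benzyl (3S)-8-(benzyloxy)-5-[4-(benzyloxy)-2-oxo-2H-pyran-6-yl]-1-oxo-6-phenyl-3-(4,4,5,5-tetramethyl-1,3,2-dioxaborolan-2-yl)-1,2,3,4-tetrahydronaphthalene-2-carboxylate (C2 epimers and enol)
Conditions: MnO2 (activated, excess), CH2Cl2, rt
Reagents that add atoms: none
Why: Benzylic oxidation with MnO2 converts only the C1 carbinol into the ketone; the hydroxyl at C3 is still masked as boron, which is no leaving group, so the enolised β-keto ester cannot aromatise by β-elimination.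

**Step 13**
Reactants: 18 benzyl (3S)-8-(benzyloxy)-5-[4-(benzyloxy)-2-oxo-2H-pyran-6-yl]-1-oxo-6-phenyl-3-(4,4,5,5-tetramethyl-1,3,2-dioxaborolan-2-yl)-1,2,3,4-tetrahydronaphthalene-2-carboxylate
Product: 20 (S)-8-hydroxy-5-(4-hydroxy-2-oxo-2H-pyran-6-yl)-6-phenyl-3-(4,4,5,5-tetramethyl-1,3,2-dioxaborolan-2-yl)-3,4-dihydronaphthalen-1(2H)-one, via keto acid 19 (not isolated)
Conditions: H2 (1 atm), Pd/C, EtOAc, rt; then 40 °C
Reagents that add atoms: none
Why: Hydrogenolysis cleaves the benzyl ester and both benzyl ethers, and the β-keto acid then loses CO2 through its cyclic enol transition state under neutral conditions, which removes the activating carboxyl from C2 and leaves C3 untouched.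

**Step 14**
Reactants: 20 (S)-8-hydroxy-5-(4-hydroxy-2-oxo-2H-pyran-6-yl)-6-phenyl-3-(4,4,5,5-tetramethyl-1,3,2-dioxaborolan-2-yl)-3,4-dihydronaphthalen-1(2H)-one
Product: 21 (S)-3,8-dihydroxy-5-(4-hydroxy-2-oxo-2H-pyran-6-yl)-6-phenyl-3,4-dihydronaphthalen-1(2H)-one (wailupemycin F)
Conditions: NaBO3·4H2O, THF/H2O, 0 °C to rt; pH 4 work-up
Reagents that add atoms: sodium perborate, [Na+].[Na+].O[B-]1(O)OO[B-](O)(O)OO1
Why: Oxidation of the secondary alkyl boronate by peroxoborate (1,2-shift of carbon from boron to oxygen with retention) unveils the 3S hydroxyl; this is the standard mild conversion of β-boryl ketones into β-hydroxy ketones without dehydration.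

**Compound list**
1 | 2,4-dihydroxy-6-methylbenzaldehyde | Cc1cc(O)cc(O)c1C=O | starting material
2 | 4-formyl-3-hydroxy-5-methylphenyl trifluoromethanesulfonate | Cc1cc(OS(=O)(=O)C(F)(F)F)cc(O)c1C=O | intermediate
3 | phenylboronic acid | OB(O)c1ccccc1 | starting material
4 | 2-hydroxy-6-methyl-4-phenylbenzaldehyde | Cc1cc(-c2ccccc2)cc(O)c1C=O | intermediate
5 | 3-bromo-6-hydroxy-2-methyl-4-phenylbenzaldehyde | Cc1c(Br)c(-c2ccccc2)cc(O)c1C=O | intermediate
6 | 6-(benzyloxy)-3-bromo-2-methyl-4-phenylbenzaldehyde | Cc1c(Br)c(-c2ccccc2)cc(OCc2ccccc2)c1C=O | intermediate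
7 | (S)-4-benzyloxazolidin-2-one | O=C1N[C@@H](Cc2ccccc2)CO1 | starting material
8 | propiolic acid | C#CC(=O)O | starting material
9 | (S)-4-benzyl-3-propioloyloxazolidin-2-one | C#CC(=O)N1[C@@H](Cc2ccccc2)COC1=O | intermediate
10 | (S)-4-benzyl-3-[(E)-3-(4,4,5,5-tetramethyl-1,3,2-dioxaborolan-2-yl)acryloyl]oxazolidin-2-one | O=C(/C=C/B1OC(C)(C)C(C)(C)O1)N1[C@@H](Cc2ccccc2)COC1=O | intermediate
11 | photoenol of 6 (not isolated): 1-(benzyloxy)-4-bromo-6-(hydroxymethylidene)-5-methylidene-3-phenylcyclohexa-1,3-diene, hydroxyl anti to the methylidene-bearing carbon | O/C=C1/C(=C)C(Br)=C(c2ccccc2)C=C1OCc1ccccc1 | intermediate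
12 | (S)-4-benzyl-3-[(1R,2R,3S)-8-(benzyloxy)-5-bromo-1-hydroxy-6-phenyl-3-(4,4,5,5-tetramethyl-1,3,2-dioxaborolan-2-yl)-1,2,3,4-tetrahydronaphthalene-2-carbonyl]oxazolidin-2-one (1-OH and 2-acyl cis, 2-acyl and 3-boryl trans) | O[C@@H]1[C@H](C(=O)N3[C@@H](Cc4ccccc4)COC3=O)[C@@H](B3OC(C)(C)C(C)(C)O3)Cc2c1c(OCc1ccccc1)cc(-c1ccccc1)c2Br | intermediate
13 | benzyl (1R,2R,3S)-8-(benzyloxy)-5-bromo-1-hydroxy-6-phenyl-3-(4,4,5,5-tetramethyl-1,3,2-dioxaborolan-2-yl)-1,2,3,4-tetrahydronaphthalene-2-carboxylate | O[C@@H]1[C@H](C(=O)OCc3ccccc3)[C@@H](B3OC(C)(C)C(C)(C)O3)Cc2c1c(OCc1ccccc1)cc(-c1ccccc1)c2Br | intermediate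
14 | 6-chloro-4-hydroxy-2H-pyran-2-one | O=c1cc(O)cc(Cl)o1 | starting material
15 | 4-(benzyloxy)-6-chloro-2H-pyran-2-one | O=c1cc(OCc2ccccc2)cc(Cl)o1 | intermediate
16 | 4-(benzyloxy)-6-(tributylstannyl)-2H-pyran-2-one | CCCC[Sn](CCCC)(CCCC)c1cc(OCc2ccccc2)cc(=O)o1 | intermediate
17 | benzyl (1R,2R,3S)-8-(benzyloxy)-5-[4-(benzyloxy)-2-oxo-2H-pyran-6-yl]-1-hydroxy-6-phenyl-3-(4,4,5,5-tetramethyl-1,3,2-dioxaborolan-2-yl)-1,2,3,4-tetrahydronaphthalene-2-carboxylate | O[C@@H]1[C@H](C(=O)OCc3ccccc3)[C@@H](B3OC(C)(C)C(C)(C)O3)Cc2c1c(OCc1ccccc1)cc(-c1ccccc1)c2-c1cc(OCc2ccccc2)cc(=O)o1 | intermediate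
18 | benzyl (3S)-8-(benzyloxy)-5-[4-(benzyloxy)-2-oxo-2H-pyran-6-yl]-1-oxo-6-phenyl-3-(4,4,5,5-tetramethyl-1,3,2-dioxaborolan-2-yl)-1,2,3,4-tetrahydronaphthalene-2-carboxylate (C2 labile: epimers and enol) | O=C1C(C(=O)OCc3ccccc3)[C@@H](B3OC(C)(C)C(C)(C)O3)Cc2c1c(OCc1ccccc1)cc(-c1ccccc1)c2-c1cc(OCc2ccccc2)cc(=O)o1 | intermediate
19 | (3S)-8-hydroxy-5-(4-hydroxy-2-oxo-2H-pyran-6-yl)-1-oxo-6-phenyl-3-(4,4,5,5-tetramethyl-1,3,2-dioxaborolan-2-yl)-1,2,3,4-tetrahydronaphthalene-2-carboxylic acid (not isolated) | O=C1C(C(=O)O)[C@@H](B3OC(C)(C)C(C)(C)O3)Cc2c1c(O)cc(-c1ccccc1)c2-c1cc(O)cc(=O)o1 | intermediate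
20 | (S)-8-hydroxy-5-(4-hydroxy-2-oxo-2H-pyran-6-yl)-6-phenyl-3-(4,4,5,5-tetramethyl-1,3,2-dioxaborolan-2-yl)-3,4-dihydronaphthalen-1(2H)-one | O=C1C[C@@H](B3OC(C)(C)C(C)(C)O3)Cc2c1c(O)cc(-c1ccccc1)c2-c1cc(O)cc(=O)o1 | intermediate
21 | (S)-3,8-dihydroxy-5-(4-hydroxy-2-oxo-2H-pyran-6-yl)-6-phenyl-3,4-dihydronaphthalen-1(2H)-one (wailupemycin F) | O=C1C[C@@H](O)Cc2c1c(O)cc(-c1ccccc1)c2-c1cc(O)cc(=O)o1 | target

**Summary**
Total step count: 14. Longest linear sequence: 10 steps (steps 1–4, 7, 8, 11–14).

Steps most likely to fail: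

1. Step 7. The photoenol may revert to the aldehyde faster than the β-substituted dienophile captures it, titanium isopropoxide may cleave the imide, or the auxiliary may discriminate the two dienophile faces poorly. The fallback sets out from 6 and comes back to the route at 13. Auxiliary control would be replaced by ligand control: commercial benzyl propiolate would be borylated as in step 6 (benzyl alcohol as proton source) to benzyl (E)-3-(4,4,5,5-tetramethyl-1,3,2-dioxaborolan-2-yl)acrylate F1. Aldehyde 6 would then be irradiated at 365 nm with F1 in the presence of Ti(Oi-Pr)4 and one equivalent of a TADDOL-type chiral diol, the ligand antipode being chosen to deliver the 3S series. This enantioselective photoenolization/Diels–Alder reaction gives benzyl ester 13 directly and leaves out step 8.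

2. Step 11. Transmetalation from the electron-poor stannane to the doubly ortho-flanked arylpalladium species may be slower than protodestannylation and homocoupling of the stannane. The fallback sets out from 13 and comes back at 17, with the polarity of the coupling reversed. Bromide 13 would be borylated (B2pin2, KOAc, Pd(dppf)Cl2, 1,4-dioxane, 90 °C) to benzyl (1R,2R,3S)-8-(benzyloxy)-1-hydroxy-6-phenyl-3,5-bis(4,4,5,5-tetramethyl-1,3,2-dioxaborolan-2-yl)-1,2,3,4-tetrahydronaphthalene-2-carboxylate F2. Its aryl boronate would then be coupled selectively (Suzuki–Miyaura; Pd(OAc)2, SPhos, K3PO4, THF/H2O, 40 °C) with chloropyranone 15, the secondary alkyl boronate staying inert, to give 17.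

3. Step 14. Peroxide attack on the free ortho-hydroxyaryl ketone (Dakin-type aryl migration) or base-induced loss of water from the newly formed β-hydroxy ketone may compete with C–B oxidation. The fallback sets out from 18 and comes back at 21; it unmasks the groups in a different order so that boron is oxidised while both phenolic oxygens are still benzylated. The benzyl ester of 18 alone would be cleaved with Pd(OAc)2, Et3SiH and Et3N (benzyl ethers stay), and decarboxylation on work-up would give (S)-8-(benzyloxy)-5-[4-(benzyloxy)-2-oxo-2H-pyran-6-yl]-6-phenyl-3-(4,4,5,5-tetramethyl-1,3,2-dioxaborolan-2-yl)-3,4-dihydronaphthalen-1(2H)-one F3. Perborate oxidation would then give (S)-8-(benzyloxy)-5-[4-(benzyloxy)-2-oxo-2H-pyran-6-yl]-3-hydroxy-6-phenyl-3,4-dihydronaphthalen-1(2H)-one F4, and hydrogenolysis (H2, Pd/C, EtOAc) would end the route at 21.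

**Further compounds**
F1 | step 7 | benzyl (E)-3-(4,4,5,5-tetramethyl-1,3,2-dioxaborolan-2-yl)acrylate | O=C(/C=C/B1OC(C)(C)C(C)(C)O1)OCc1ccccc1
F2 | step 11 | benzyl (1R,2R,3S)-8-(benzyloxy)-1-hydroxy-6-phenyl-3,5-bis(4,4,5,5-tetramethyl-1,3,2-dioxaborolan-2-yl)-1,2,3,4-tetrahydronaphthalene-2-carboxylate | O[C@@H]1[C@H](C(=O)OCc3ccccc3)[C@@H](B3OC(C)(C)C(C)(C)O3)Cc2c1c(OCc1ccccc1)cc(-c1ccccc1)c2B1OC(C)(C)C(C)(C)O1
F3 | step 14 | (S)-8-(benzyloxy)-5-[4-(benzyloxy)-2-oxo-2H-pyran-6-yl]-6-phenyl-3-(4,4,5,5-tetramethyl-1,3,2-dioxaborolan-2-yl)-3,4-dihydronaphthalen-1(2H)-one | O=C1C[C@@H](B3OC(C)(C)C(C)(C)O3)Cc2c1c(OCc1ccccc1)cc(-c1ccccc1)c2-c1cc(OCc2ccccc2)cc(=O)o1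
F4 | step 14 | (S)-8-(benzyloxy)-5-[4-(benzyloxy)-2-oxo-2H-pyran-6-yl]-3-hydroxy-6-phenyl-3,4-dihydronaphthalen-1(2H)-one | O=C1C[C@@H](O)Cc2c1c(OCc1ccccc1)cc(-c1ccccc1)c2-c1cc(OCc2ccccc2)cc(=O)o1
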